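**Retrosynthetic overview**

1. Numbering: bicyclo[3.3.1]nonane core with C1 (benzoyl-bearing bridgehead), C2–C4, C5 (bridgehead with the free prenyl), C6 (CH2), C7 (CH), C8 (CMe2), C9 (bridging C=O); C10–C11–C12 = CH2–CH–CMe2 of the C7 prenyl; C13–C14–C15 = CH2–CH–CMe2 of the C3 prenyl; ring A = C1–C2–C3–C4–C5–C9, ring B = C1–C9–C5–C6–C7–C8.
2. Last disconnection: the C3–C11 bond, the peroxide C12–O–O–C14 and the C15–OOH group are removed in one aerobic radical cascade. This leads back to an enolised bicyclo[3.3.1]nonane trione whose C7 prenyl is endo (toward C3).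
3. The endo C7 prenyl comes from an exocyclic C7=C10 methylene by exo-face hydroboration and B-alkyl Suzuki coupling. The methylene compound comes from a monocyclic dienone by closure of ring B through the C1–C8 bond, an oxidative umpolung cyclisation.
4. Enabling feature: C1 is the methine carbon of the β-triketone C2(=O)/C9(=O)/benzoyl and, once O4 is a methyl ether, the only enolisable carbon of ring A. C8 is the γ-carbon of the allyl unit C8=C7–C10, whose α-carbon C10 can carry silicon, so an electrophilic C1 is attacked by C8 and the charge at C7 is released as the C7=C10 alkene.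
5. The dienone comes from enantioselective alkylative dearomatisation of a 4-O-methyl-3,5-diprenyl benzophenone. This sets C5, the only stereocenter made by a catalyst; C1, C7, C3, C11 and C14 are relayed from it. Ring order: ring A (from the arene), then ring B, then both seven-membered carbocycles of the homoadamantane together with the 1,2-dioxepane.

Key step: step 7

Remark on the chemistry: enolised β-di- and β-triketones are drawn as one tautomer (the others equilibrate), and CIP descriptors refer to the tautomer drawn.

**Route**

Step 1
Reactants: 1 2,4,6-trihydroxybenzophenone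
Product: 2 (2,6-dihydroxy-4-methoxyphenyl)(phenyl)methanone
Conditions: MeI (1.05 equiv), K2CO3 (1.1 equiv), acetone, 0 °C → rt
Reagents that add atoms: iodomethane, CI
Why: Williamson O-methylation; the 4-hydroxyl, para to the benzoyl group, is the most acidic phenol and the only one that cannot hydrogen-bond to the ketone, so one equivalent of MeI should alkylate it selectively.

Step 2
Reactants: 2 (2,6-dihydroxy-4-methoxyphenyl)(phenyl)methanone; 3 1-bromo-3-methylbut-2-ene (prenyl bromide)
Product: 4 [2,6-dihydroxy-4-methoxy-3,5-bis(3-methylbut-2-en-1-yl)phenyl](phenyl)methanone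
Conditions: 3 (2.2 equiv), 10% aq. KOH, 0 °C
Reagents that add atoms: none
Why: C-prenylation of an ambident phenoxide in water; each free ring carbon is ortho to one phenoxide oxygen and para to the other, and the protic medium disfavours O-alkylation.

Step 3
Reactants: 5 ethyl but-2-ynoate; 6 (trimethylsilyl)methyl trifluoromethanesulfonate
Product: 8 ethyl 3-methyl-2-[(trimethylsilyl)methyl]but-2-enoate, via vinylcuprate adduct 7 (not isolated)
Conditions: Me2CuLi (from MeLi and CuI), THF, −78 °C; then 6, −78 → 0 °C
Reagents that add atoms: lithium dimethylcuprate, [Li+].C[Cu-]C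
Why: conjugate syn-carbocupration of the ynoate puts methyl on C3 and copper on C2, and the α-cuprio acrylate is C-alkylated by the reactive primary triflate; both β-substituents are methyl, so no alkene geometry arises.

Step 4
Reactants: 8 ethyl 3-methyl-2-[(trimethylsilyl)methyl]but-2-enoate
Product: 9 3-methyl-2-[(trimethylsilyl)methyl]but-2-en-1-ol
Conditions: iBu2AlH (2.2 equiv), CH2Cl2, −78 °C; aqueous potassium sodium tartrate work-up
Reagents that add atoms: none
Why: 1,2-reduction of the α,β-unsaturated ester to the allylic alcohol by two hydrides; the allylsilane is inert to the hydride.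

Step 5
Reactants: 9 3-methyl-2-[(trimethylsilyl)methyl]but-2-en-1-ol
Product: 10 [2-(bromomethyl)-3-methylbut-2-en-1-yl]trimethylsilane
Conditions: CBr4, PPh3, CH2Cl2, 0 °C
Reagents that add atoms: tetrabromomethane, BrC(Br)(Br)Br
Why: Appel bromination under neutral conditions, chosen because protic acid would protodesilylate the allylsilane; the primary bromide with the tetrasubstituted alkene is the stable allylic isomer.

Step 6
Reactants: 4 [2,6-dihydroxy-4-methoxy-3,5-bis(3-methylbut-2-en-1-yl)phenyl](phenyl)methanone; 10 [2-(bromomethyl)-3-methylbut-2-en-1-yl]trimethylsilane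
Product: 11 (4R)-2-benzoyl-3-hydroxy-5-methoxy-4,6-bis(3-methylbut-2-en-1-yl)-4-{3-methyl-2-[(trimethylsilyl)methyl]but-2-en-1-yl}cyclohexa-2,5-dien-1-one
Conditions: N-(9-anthracenylmethyl)-O-allylcinchonidinium bromide (10 mol %), CsOH·H2O (2.5 equiv), toluene–CH2Cl2, −45 °C
Reagents that add atoms: none
Why: alkylative dearomatisation under asymmetric phase-transfer catalysis; the phenoxide is C-alkylated by the allylic bromide at a prenyl-bearing ring carbon, and the chiral ammonium cation paired with the phenoxide differentiates the enantiotopic faces at that carbon, setting the quaternary center C5 as R in 11 (the pseudoenantiomeric cinchoninium salt is taken if the sense proves opposite).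

Step 7
Reactants: 11 (4R)-2-benzoyl-3-hydroxy-5-methoxy-4,6-bis(3-methylbut-2-en-1-yl)-4-{3-methyl-2-[(trimethylsilyl)methyl]but-2-en-1-yl}cyclohexa-2,5-dien-1-one
Product: 12 (1S,5S)-1-benzoyl-4-methoxy-8,8-dimethyl-7-methylidene-3,5-bis(3-methylbut-2-en-1-yl)bicyclo[3.3.1]non-3-ene-2,9-dione
Conditions: PhI(OAc)2 (1.1 equiv), (CF3)2CHOH–CH2Cl2 (1:3), −40 → −10 °C
Reagents that add atoms: none
Why: Proposed new method: the acidic β-triketone enol exchanges onto PhI(OAc)2 to give an enol-bound trivalent iodine species in which C1 is electrophilic, the γ-carbon C8 of the tethered allylsilane attacks C1 as PhI leaves, and the β-silyl cation at C7 gives up Me3Si to acetate, leaving the C7=C10 methylene. The closest known reactions are the PhI(OAc)2-mediated oxidative Hosomi–Sakurai allylation of phenols in fluorinated alcohols and the allylation of ketone-derived enolonium species with allylsilanes. Ring B closes 6-endo-trig (SE2′ at the allylsilane), which joins the two quaternary carbons C1 and C8. C1 is the only new stereocenter and is controlled by C5, because C8 can reach C1 only on the face of ring A that carries C6, so the bicyclo[3.3.1]nonane should form as one diastereomer. The step needs C1 over C3, secured by the O4 methyl ether that leaves the triketone as the only group able to bind iodine, and the allylsilane over the two prenyl alkenes and over five-ring closure at C7, secured by the β-silicon effect that raises the nucleophilicity of this alkene and places the developing charge at C7. Low temperature and short contact time are used because the new C1–C8 bond is allylic and could ionise in the acidic medium.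

Step 8
Reactants: 12 (1S,5S)-1-benzoyl-4-methoxy-8,8-dimethyl-7-methylidene-3,5-bis(3-methylbut-2-en-1-yl)bicyclo[3.3.1]non-3-ene-2,9-dione; 13 1-bromo-2-methylprop-1-ene
Product: 15 (1S,5S,7S)-1-benzoyl-4-methoxy-8,8-dimethyl-3,5,7-tris(3-methylbut-2-en-1-yl)bicyclo[3.3.1]non-3-ene-2,9-dione, via alkylborane 14 (not isolated)
Conditions: 9-BBN (1.5 equiv), THF, 0 °C → rt; then 13, PdCl2(dppf) (5 mol %), AsPh3, Cs2CO3, DMF–H2O, rt
Reagents that add atoms: 9-borabicyclo[3.3.1]nonane, B1C2CCCC1CCC2 (supplies the boron of 14; only its hydrogen stays in 15)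
Why: hydroboration then B-alkyl Suzuki–Miyaura coupling; 9-BBN should add only to the 1,1-disubstituted C7=C10 alkene and from the exo face syn to the C9 bridge, because the endo face of C7 lies against the C2–C3–C4 bridge, so H7 becomes exo and C10 endo (C7 set as S by substrate control), and coupling of the primary alkylborane with the alkenyl bromide completes the endo prenyl group without touching C7.

Step 9
Reactants: 15 (1S,5S,7S)-1-benzoyl-4-methoxy-8,8-dimethyl-3,5,7-tris(3-methylbut-2-en-1-yl)bicyclo[3.3.1]non-3-ene-2,9-dione
Product: 16 (1S,5S,7S)-1-benzoyl-4-hydroxy-8,8-dimethyl-3,5,7-tris(3-methylbut-2-en-1-yl)bicyclo[3.3.1]non-3-ene-2,9-dione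
Conditions: LiCl (10 equiv), DMSO, 120 °C; dilute HCl work-up
Reagents that add atoms: none
Why: O-demethylation of the vinylogous methyl ester by chloride in a dipolar aprotic solvent (SN2 at the methyl carbon, Krapcho-type) releases the enolised β-diketone; no stereocenter is enolisable, since C1 and C5 are quaternary bridgeheads and C7 is remote.

Step 10
Reactants: 16 (1S,5S,7S)-1-benzoyl-4-hydroxy-8,8-dimethyl-3,5,7-tris(3-methylbut-2-en-1-yl)bicyclo[3.3.1]non-3-ene-2,9-dione
Product: 17 target peroxide (homoadamantane trione with C3–C11 bond, C12–O–O–C14 1,2-dioxepane and C15 hydroperoxide)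
Conditions: Mn(OAc)3·2H2O (5 mol %), O2 (1 atm), AcOH, 15 °C, 0.005 M, dark
Reagents that add atoms: dioxygen, O=O
Why: aerobic radical cyclisation–peroxidation cascade of a 1,3-diketone initiated by trivalent manganese (the reaction type of Mn(OAc)3/O2 syntheses of cyclic peroxides from 1,3-dicarbonyls and alkenes and of thiol–olefin co-oxygenation): the C3 radical closes 7-exo onto C11 of the endo C7 prenyl, reachable only on the face syn to C7 and with the C12 terminus turned toward C6 and away from the C8 methyl groups (sets C3 and C11), the tertiary C12 radical captures O2, the peroxyl radical closes 7-exo onto C14 of the C3 prenyl through a chair-like transition state with the C15 terminus pseudo-equatorial (expected to set C14 as in the target), and the C15 radical captures a second O2 and is reduced by Mn(OAc)2/AcOH to the hydroperoxide with return of Mn(OAc)3.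

**Compound list**

1 | 2,4,6-trihydroxybenzophenone | O=C(c1ccccc1)c1c(O)cc(O)cc1O | starting material
2 | (2,6-dihydroxy-4-methoxyphenyl)(phenyl)methanone | COc1cc(O)c(C(=O)c2ccccc2)c(O)c1 | intermediate
3 | 1-bromo-3-methylbut-2-ene (prenyl bromide) | CC(C)=CCBr | starting material
4 | [2,6-dihydroxy-4-methoxy-3,5-bis(3-methylbut-2-en-1-yl)phenyl](phenyl)methanone | COc1c(CC=C(C)C)c(O)c(C(=O)c2ccccc2)c(O)c1CC=C(C)C | intermediate
5 | ethyl but-2-ynoate | CCOC(=O)C#CC | starting material
6 | (trimethylsilyl)methyl trifluoromethanesulfonate | C[Si](C)(C)COS(=O)(=O)C(F)(F)F | starting material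
7 | lithium (1-ethoxycarbonyl-2-methylprop-1-en-1-yl)(methyl)cuprate, vinylcuprate adduct (not isolated) | [Li+].CCOC(=O)C([Cu-]C)=C(C)C | intermediate
8 | ethyl 3-methyl-2-[(trimethylsilyl)methyl]but-2-enoate | CCOC(=O)C(C[Si](C)(C)C)=C(C)C | intermediate
9 | 3-methyl-2-[(trimethylsilyl)methyl]but-2-en-1-ol | CC(C)=C(CO)C[Si](C)(C)C | intermediate
10 | [2-(bromomethyl)-3-methylbut-2-en-1-yl]trimethylsilane | CC(C)=C(CBr)C[Si](C)(C)C | intermediate
11 | (4R)-2-benzoyl-3-hydroxy-5-methoxy-4,6-bis(3-methylbut-2-en-1-yl)-4-{3-methyl-2-[(trimethylsilyl)methyl]but-2-en-1-yl}cyclohexa-2,5-dien-1-one | CC(C)=CC[C@@]1(CC(C[Si](C)(C)C)=C(C)C)C(O)=C(C(=O)c2ccccc2)C(=O)C(CC=C(C)C)=C1OC | intermediate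
12 | (1S,5S)-1-benzoyl-4-methoxy-8,8-dimethyl-7-methylidene-3,5-bis(3-methylbut-2-en-1-yl)bicyclo[3.3.1]non-3-ene-2,9-dione | CC(C)=CC[C@]12CC(=C)C(C)(C)[C@@](C(=O)c3ccccc3)(C2=O)C(=O)C(CC=C(C)C)=C1OC | intermediate
13 | 1-bromo-2-methylprop-1-ene | CC(C)=CBr | starting material
14 | 9-{[(1S,5S,7S)-1-benzoyl-4-methoxy-8,8-dimethyl-3,5-bis(3-methylbut-2-en-1-yl)-2,9-dioxobicyclo[3.3.1]non-3-en-7-yl]methyl}-9-borabicyclo[3.3.1]nonane, H7 exo and CH2B endo (not isolated) | CC(C)=CC[C@]12C[C@H](CB3C4CCCC3CCC4)C(C)(C)[C@@](C(=O)c3ccccc3)(C2=O)C(=O)C(CC=C(C)C)=C1OC | intermediate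
15 | (1S,5S,7S)-1-benzoyl-4-methoxy-8,8-dimethyl-3,5,7-tris(3-methylbut-2-en-1-yl)bicyclo[3.3.1]non-3-ene-2,9-dione, C7 prenyl endo | CC(C)=CC[C@]12C[C@H](CC=C(C)C)C(C)(C)[C@@](C(=O)c3ccccc3)(C2=O)C(=O)C(CC=C(C)C)=C1OC | intermediate
16 | (1S,5S,7S)-1-benzoyl-4-hydroxy-8,8-dimethyl-3,5,7-tris(3-methylbut-2-en-1-yl)bicyclo[3.3.1]non-3-ene-2,9-dione, C7 prenyl endo (7-epi-nemorosone constitution and relative configuration) | CC(C)=CC[C@]12C[C@H](CC=C(C)C)C(C)(C)[C@@](C(=O)c3ccccc3)(C2=O)C(=O)C(CC=C(C)C)=C1O | intermediate
17 | target peroxide: benzoyl homoadamantane trione with fused 1,2-dioxepane and 2-hydroperoxypropan-2-yl group, configuration as given | CC(C)=CC[C@]12C[C@@H]3C[C@@H]4C(C)(C)OO[C@H](C(C)(C)OO)C[C@@]4(C1=O)C(=O)[C@](C(=O)c1ccccc1)(C2=O)C3(C)C | target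

**Step count and risks**

Total step count: 10. Longest linear sequence: 8 steps (steps 3, 4, 5, 6, 7, 8, 9, 10).

Steps most likely to fail:

1. Step 7 (proposed new method). What may go wrong: capture of the electrophilic C1–iodine species by acetate or solvent (oxygenation at C1) before the hindered quaternary–quaternary bond forms, or ionisation of the new allylic C1–C8 bond in the acidic fluoroalcohol with allylic transposition. Fallback with known chemistry: set out from 11 and make the same bond in the one-electron manifold with Mn(OAc)3·2H2O (2.2 equiv) and Cu(OAc)2·H2O (1 equiv) in degassed AcOH at 25 °C, the established oxidative radical cyclisation of dearomatised acylphloroglucinols. The C1 radical adds to C8, the β-silyl radical at C7 is oxidised by divalent copper and loses the silyl group, and the route is rejoined at 12. Competing 5-exo closure onto the C5 prenyl is the main risk of this variant. No new compound is involved.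

2. Step 10. What may go wrong: capture of O2 by the C3 radical before the C3–C11 bond forms, reduction of the C12 peroxyl radical before the seven-membered peroxide closes, poor facial selectivity at C14, or manganese-induced decomposition of the hydroperoxide. Fallback: separate the carbon–carbon bond formation from the oxygenation. From 16, Mn(OAc)3·2H2O and Cu(OAc)2·H2O in degassed AcOH should give the isopropenyl homoadamantane trione F1 , the C12 radical being oxidised by divalent copper to the less substituted alkene. Cobalt-catalysed Isayama–Mukaiyama peroxidation of F1 with Co(thd)2 (thd = 2,2,6,6-tetramethylheptane-3,5-dionate), Et3SiH and O2 in ClCH2CH2Cl regenerates the C12 radical by hydrogen-atom transfer to the isopropenyl group. After O2 capture and peroxyl ring closure onto C14, the second peroxyl group should be trapped to give the target triethylsilyl peroxide F2 . HF·pyridine in THF then removes silicon from F2 and the route comes back at 17.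

3. Step 6. What may go wrong: poor discrimination of the enantiotopic faces at C5 by the ion pair (low enantiomeric excess), or competing O-alkylation. Fallback: from 4 and 10 with achiral Bu4NBr and CsOH make the racemic dienone F3 , then resolve it classically. The acidic triketone enol of F3 forms diastereomeric salts with 1-phenylethylamine, used as whichever enantiomer crystallises with (R)-11. The 1-phenylethylammonium salt F4 of the (4R) enantiomer is purified by fractional crystallisation, and dilute acid releases the free enol from F4 , rejoining the route at 11.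

Further compounds

F0 | step 7 | none | none
F1 | step 10 | homoadamantane trione with C3–C11 bond and prop-1-en-2-yl group at C11, C3 and C5 prenyls intact | CC(C)=CC[C@]12C[C@@H]3C[C@H](C(C)=C)[C@](CC=C(C)C)(C1=O)C(=O)[C@](C(=O)c1ccccc1)(C2=O)C3(C)C
F2 | step 10 | triethylsilyl peroxide of target 17 | CC(C)=CC[C@]12C[C@@H]3C[C@@H]4C(C)(C)OO[C@H](C(C)(C)OO[Si](CC)(CC)CC)C[C@@]4(C1=O)C(=O)[C@](C(=O)c1ccccc1)(C2=O)C3(C)C
F3 | step 6 | racemic 11 | CC(C)=CCC1(CC(C[Si](C)(C)C)=C(C)C)C(O)=C(C(=O)c2ccccc2)C(=O)C(CC=C(C)C)=C1OC
F4 | step 6 | 1-phenylethylammonium salt of (R)-11 (one amine enantiomer, its stereocenter left unspecified in the SMILES) | CC(C)=CC[C@@]1(CC(C[Si](C)(C)C)=C(C)C)C([O-])=C(C(=O)c2ccccc2)C(=O)C(CC=C(C)C)=C1OC.CC([NH3+])c1ccccc1
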